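Count the acid. Two chemists dispute this flask.

common to all: nucleophile 1.05 equiv

| flask | electrophile | free base | protic impurity | remark | time |
|---|---|---|---|---|---|
| noon | 1 mM | 0.50 equiv | 1 mM | run made earlier |  |
| midnight | 1 mM | 2 equiv | 1 mM | run made earlier |  |
| dawn | 1 mM | 1 equiv | 1.5 mM | run made earlier |  |
| flask | 1.0 mM | 1.00 equiv | 1.00 mM |  | 3.0 min |

| run | time / min | electrophile / % | target / % |
|---|---|---|---|
| noon | 0.250 | 67.9 | 9.5 |
| noon | 0.417 | 56.4 | 11.4 |
| noon | 0.833 | 37.6 | 16.4 |
| noon | 1.50 | 24.1 | 17.5 |
| noon | 3.00 | 9.3 | 18.7 |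
| midnight | 0.667 | 41.2 | 17.0 |
| midnight | 1.33 | 26.4 | 18.9 |
| midnight | 2.00 | 16.1 | 18.8 |
| midnight | 2.50 | 12.4 | 20.2 |
| midnight | 3.00 | 8.4 | 20.6 |
| dawn | 0.250 | 56.6 | 8.2 |
| dawn | 0.417 | 43.3 | 11.1 |
| dawn | 0.833 | 24.2 | 13.0 |
| dawn | 1.50 | 10.3 | 15.9 |
| dawn | 3.00 | 4.9 | 16.7 |

(standard deviation of a reading: 1 percentage point)

* part of the electrophile that has reacted at 3.0 min
* share of the unused nucleophile that is free and not bound as protonated nucleophile, at 3.0 min

- the earlier runs do not show how much of nucleophile is bound; that part of a forecast is a guess

Noon and midnight carry the flask's protic impurity and bracket its free base. At 3.00 min they keep 9.3% and 8.4% of the electrophile. Their target stands at 18.7% and 20.6% and gains slowly.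

The first chemist makes the forecast: 91% reacted (88.5% to 93%) and a free share of 15% (6% to 35%). Her view is that nucleophile is being shut off, “implying free nucleophile of about 0.12–0.14 mM out of about 0.85 mM unused”.

The second chemist expects a similar conversion but a different share. He assumes each target sets free one acid, so protonated nucleophile stays at or below the target made, T. He freezes T at the noon and midnight mean, 0.197 mM.

Next he needs F, the free nucleophile. Target gain per electrophile is a pseudo-first-order constant that follows F. Early in noon it is 0.453 min⁻¹. Late, averaged over noon and midnight, it is 0.0532 min⁻¹. So F is about 0.123 mM, a rough reading given the scatter of 1 percentage point.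

Then F/(F+T) comes to 38.6%. This is the free floor, the least free share his ceiling allows. His floor and her 15% differ.

The flask gives 89.3% reacted and a free share of 42.5%, above his floor.

    electrophile + nucleophile → acid set free + target (k = 9.40 L mol⁻¹ s⁻¹)
    nucleophile + acid set free ⇌ protonated nucleophile, settled at all times (K = 6.90 × 10⁶ L mol⁻¹)
    acid set free + free base ⇌ salt of the base, settled at all times (K = 3.00 × 10⁵ L mol⁻¹)
    electrophile + protic impurity → quenched substrate (k = 21.0 L mol⁻¹ s⁻¹)
    2 nucleophile → self-condensation product (k = 16.0 L mol⁻¹ s⁻¹)

At 3.0 min this flask holds 0.146 mM of protonated nucleophile, under its target of 0.202 mM. Unused nucleophile is 0.254 mM. The simulated free amount puts this flask's floor at 34.8%. The neighbour charged with 0.25 mM of protic impurity comes nearer her view: its share lies inside her range, though above her 15%. There target is 27.8% and 6.68% of the nucleophile charge is free, so the floor is 20.2%. That neighbour's free share stands at 28.3%.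

The runs were generated by integration for an exercise, and the scatter is random.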